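**Plan**
- The retrosynthesis first cuts the depside ester C–O bond between the ring A carboxyl carbon and O4 of ring B, giving a ring A acid and a ring B phenol that share one carbon skeleton and so descend from a single resorcylate.
- That resorcylate is opened at its arene C1–C6 bond (chain C2–C7, aldol) and its ester C–O bond (benzyl alcohol plus acylketene), leading back to a diketo-dioxinone. The chain is cut at C6–C7 and C4–C5 (two Claisen acylations) to 2,2,6-trimethyl-1,3-dioxin-4-one, acetyl chloride and ketal-masked 3-oxooctanoic acid.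
- Forward: the chain is joined at C4–C5, then C6–C7, and one thermolysis with benzyl alcohol closes the arene that serves as both rings. One portion is 4-O-allylated, 2-O-methylated and deallylated (ring B phenol); the other is 4-O-methylated, 2-O-methoxymethylated and debenzylated (ring A acid). The rings are united last by esterification, acid then removes both ketals and the methoxymethyl group, and hydrogenolysis frees the carboxyl.
- The enabling feature: rings A and B are the same C14 resorcylate, with the carboxyl carbon on C1, oxygen on C2 and C4 and a 2-oxoheptyl arm on C6. This is the C2-to-C7 fold of a 3,5,7,9-tetraoxotetradecanoate whose C9 carbonyl can be held as a dioxolane.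
- Stereochemistry: the target has no stereocentre, so none has to be set or preserved.

Key step: step 5

Remark: the aldol adduct 13 forms as a diastereomer mixture whose two stereocentres are erased on aromatisation, so it is drawn without configuration; LiN(iPr)2 and LiN(SiMe3)2 are taken as commercial solutions.

**Route**

Step 1
Reactants: 1 methyl 3-oxooctanoate; 2 ethylene glycol
Product: 3 methyl (2-pentyl-1,3-dioxolan-2-yl)acetate
Conditions: p-TsOH·H2O (cat.), PhMe, reflux, Dean–Stark
Reagents that add atoms: none
Why: Acid-catalysed ketalisation of the ketone of a β-keto ester with azeotropic removal of water is a standard dioxolane formation in which the ester carbonyl does not compete.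

Step 2
Reactants: 3 methyl (2-pentyl-1,3-dioxolan-2-yl)acetate
Product: 4 (2-pentyl-1,3-dioxolan-2-yl)acetic acid
Conditions: LiOH, THF–MeOH–H2O, rt; then 1 M HCl to pH 4, 0 °C
Reagents that add atoms: lithium hydroxide, [Li+].[OH-]
Why: Saponification of an unhindered methyl ester leaves the base-stable dioxolane untouched, and the brief cold acidification to pH 4 should free the acid without opening the ketal.

Step 3
Reactants: 5 2,2,6-trimethyl-4H-1,3-dioxin-4-one; 6 acetyl chloride
Product: 7 2,2-dimethyl-6-(2-oxopropyl)-4H-1,3-dioxin-4-one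
Conditions: LiN(SiMe3)2, THF, −78 °C; then AcCl (0.5 equiv per enolate), −78 °C; aq. NH4Cl
Reagents that add atoms: none
Why: This is a crossed Claisen C-acylation of the lithium dienolate of the dioxinone at its γ-carbon (chain C4–C5 bond), and the excess enolate takes up the proton of the more acidic product so that a second acylation is suppressed.

Step 4
Reactants: 7 2,2-dimethyl-6-(2-oxopropyl)-4H-1,3-dioxin-4-one; 4 (2-pentyl-1,3-dioxolan-2-yl)acetic acid
Product: 9 6-[2,4-dioxo-5-(2-pentyl-1,3-dioxolan-2-yl)pentyl]-2,2-dimethyl-4H-1,3-dioxin-4-one, via acyl imidazolide 8 (not isolated)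
Conditions: 4, 1,1'-carbonyldiimidazole, THF, rt; separately 7, LiN(iPr)2 (2.1 equiv, dianion in excess over 8), THF, −78 °C; add the solution of 8, −78 to −40 °C; aq. NH4Cl
Reagents that add atoms: none
Why: This is a Claisen condensation of a 1,3-dicarbonyl dianion, which reacts at its terminal and more basic carbon with the acyl imidazolide (chain C6–C7 bond), the product being protected from further attack as its enolate.

Step 5
Reactants: 9 6-[2,4-dioxo-5-(2-pentyl-1,3-dioxolan-2-yl)pentyl]-2,2-dimethyl-4H-1,3-dioxin-4-one; 10 benzyl alcohol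
Product: 14 benzyl 2,4-dihydroxy-6-[(2-pentyl-1,3-dioxolan-2-yl)methyl]benzoate, via acylketene 11 (not isolated), via benzyl triketo ester 12 (not isolated), via cyclic aldol adduct 13 (not isolated)
Conditions: BnOH (2 equiv), PhMe, 110 °C; then Cs2CO3, iPrOH–CH2Cl2, rt; then AcOH, rt
Reagents that add atoms: none
Why: At 110 °C the dioxinone of 9 should undergo retro-[4+2] loss of acetone to acylketene 11, which benzyl alcohol traps as triketo ester 12; Cs2CO3 then enolises the doubly activated chain C2, which adds to the C7 ketone, and adduct 13 loses water and enolises to the arene once the mixture is made weakly acidic. The closest known reaction type is the thermolysis of diketo-dioxinones with alcohol capture of the acylketene followed by base-mediated aldol aromatisation to β-resorcylate esters. The one ring that closes (the resorcylate ring, through the new arene C1–C6 bond, chain C2–C7) does so by a 6-(enolendo)-exo-trig aldol addition. No stereocentre is created in 14, and the two of adduct 13 disappear on dehydration. The step needs one fold of the chain out of several and C-cyclisation in preference to O-cyclisation: the dioxolane at C9 removes the C4-to-C9 aldol and leaves C8 without an activated proton, the C1 ester is a poorer electrophile than the C7 ketone so Claisen closure to an acylphloroglucinol is slow, and carbonate at room temperature favours the aldol over lactonisation to a 4-hydroxy-2-pyranone. The ketal, the benzyl ester and the free phenols should all tolerate toluene at reflux, carbonate and acetic acid.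

Step 6
Reactants: 14 benzyl 2,4-dihydroxy-6-[(2-pentyl-1,3-dioxolan-2-yl)methyl]benzoate
Product: 15 benzyl 4-(allyloxy)-2-hydroxy-6-[(2-pentyl-1,3-dioxolan-2-yl)methyl]benzoate
Conditions: allyl bromide (1.05 equiv), K2CO3, acetone, rt
Reagents that add atoms: allyl bromide, C=CCBr
Why: In this Williamson etherification the 4-hydroxyl is the more acidic and unchelated phenol, whereas the 2-hydroxyl is hydrogen-bonded to the ester carbonyl and should stay free with one equivalent of halide.

Step 7
Reactants: 15 benzyl 4-(allyloxy)-2-hydroxy-6-[(2-pentyl-1,3-dioxolan-2-yl)methyl]benzoate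
Product: 16 benzyl 4-(allyloxy)-2-methoxy-6-[(2-pentyl-1,3-dioxolan-2-yl)methyl]benzoate
Conditions: MeI, K2CO3, DMF, 40 °C
Reagents that add atoms: iodomethane, CI
Why: Williamson methylation of the remaining chelated phenol proceeds in a dipolar aprotic solvent, and the allyl ether, unlike a silyl ether, cannot be lost under carbonate.

Step 8
Reactants: 16 benzyl 4-(allyloxy)-2-methoxy-6-[(2-pentyl-1,3-dioxolan-2-yl)methyl]benzoate
Product: 17 benzyl 4-hydroxy-2-methoxy-6-[(2-pentyl-1,3-dioxolan-2-yl)methyl]benzoate
Conditions: Pd(PPh3)4 (cat.), morpholine, THF, rt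
Reagents that add atoms: none
Why: Tsuji–Trost deallylation, in which zerovalent palladium ionises the aryl allyl ether and morpholine takes the allyl group, is neutral and leaves the benzyl ester and the dioxolane alone.

Step 9
Reactants: 14 benzyl 2,4-dihydroxy-6-[(2-pentyl-1,3-dioxolan-2-yl)methyl]benzoate
Product: 18 benzyl 2-hydroxy-4-methoxy-6-[(2-pentyl-1,3-dioxolan-2-yl)methyl]benzoate
Conditions: MeI (1.05 equiv), K2CO3, acetone, rt
Reagents that add atoms: iodomethane, CI
Why: Williamson methylation is selective for the unchelated 4-hydroxyl, as is usual for 2,4-dihydroxybenzoates treated with one equivalent of halide.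

Step 10
Reactants: 18 benzyl 2-hydroxy-4-methoxy-6-[(2-pentyl-1,3-dioxolan-2-yl)methyl]benzoate
Product: 19 benzyl 4-methoxy-2-(methoxymethoxy)-6-[(2-pentyl-1,3-dioxolan-2-yl)methyl]benzoate
Conditions: NaH, DMF, 0 °C; then MeOCH2Cl, 0 °C to rt
Reagents that add atoms: chloromethyl methyl ether, COCCl
Why: Williamson-type alkylation of the sodium phenoxide masks the chelated hydroxyl as a methoxymethyl ether, an acetal that survives hydrogenolysis and carbodiimide coupling and later falls in the same acid step as the dioxolanes.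

Step 11
Reactants: 19 benzyl 4-methoxy-2-(methoxymethoxy)-6-[(2-pentyl-1,3-dioxolan-2-yl)methyl]benzoate
Product: 20 4-methoxy-2-(methoxymethoxy)-6-[(2-pentyl-1,3-dioxolan-2-yl)methyl]benzoic acid
Conditions: H2 (1 atm), Pd/C, EtOAc, rt; filter, concentrate below 30 °C, use at once
Reagents that add atoms: none
Why: Catalytic hydrogenolysis cleaves the benzyl ester at the benzylic C–O bond, so the steric shielding of the carboxyl is irrelevant, and the neutral medium should leave the methoxymethyl ether and the dioxolane in place.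

Step 12
Reactants: 20 4-methoxy-2-(methoxymethoxy)-6-[(2-pentyl-1,3-dioxolan-2-yl)methyl]benzoic acid; 17 benzyl 4-hydroxy-2-methoxy-6-[(2-pentyl-1,3-dioxolan-2-yl)methyl]benzoate
Product: 21 benzyl 4-{[4-methoxy-2-(methoxymethoxy)-6-[(2-pentyl-1,3-dioxolan-2-yl)methyl]benzoyl]oxy}-2-methoxy-6-[(2-pentyl-1,3-dioxolan-2-yl)methyl]benzoate
Conditions: N,N'-dicyclohexylcarbodiimide, DMAP, CH2Cl2, 0 °C to rt
Reagents that add atoms: none
Why: In this Steglich esterification DMAP relays the acyl group from the O-acylisourea to the only free hydroxyl of 17, and the neutral conditions spare both dioxolanes and the methoxymethyl ether.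

Step 13
Reactants: 21 benzyl 4-{[4-methoxy-2-(methoxymethoxy)-6-[(2-pentyl-1,3-dioxolan-2-yl)methyl]benzoyl]oxy}-2-methoxy-6-[(2-pentyl-1,3-dioxolan-2-yl)methyl]benzoate
Product: 22 benzyl 4-{[2-hydroxy-4-methoxy-6-(2-oxoheptyl)benzoyl]oxy}-2-methoxy-6-(2-oxoheptyl)benzoate
Conditions: 2 M aq. HCl–THF, rt
Reagents that add atoms: water, O
Why: Acid-catalysed acetal hydrolysis opens both dialkyl dioxolanes and the aryl methoxymethyl ether in dilute aqueous acid, where the hindered aryl ester, the benzyl ester and the methyl ethers are inert and no free carboxyl is present to lactonise onto the new ketones.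

Step 14
Reactants: 22 benzyl 4-{[2-hydroxy-4-methoxy-6-(2-oxoheptyl)benzoyl]oxy}-2-methoxy-6-(2-oxoheptyl)benzoate
Product: 23 4-{[2-hydroxy-4-methoxy-6-(2-oxoheptyl)benzoyl]oxy}-2-methoxy-6-(2-oxoheptyl)benzoic acid
Conditions: H2 (1 atm), Pd/C, EtOAc, rt
Reagents that add atoms: none
Why: Catalytic hydrogenolysis removes the benzyl ester under neutral conditions, leaving the dialkyl ketones, the depside ester, the phenol and the methyl ethers intact, so the sensitive keto acid is released without acid or base.

**Compound list**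

1 | methyl 3-oxooctanoate | CCCCCC(=O)CC(=O)OC | starting material
2 | ethylene glycol | OCCO | starting material
3 | methyl (2-pentyl-1,3-dioxolan-2-yl)acetate | CCCCCC1(CC(=O)OC)OCCO1 | intermediate
4 | (2-pentyl-1,3-dioxolan-2-yl)acetic acid | CCCCCC1(CC(=O)O)OCCO1 | intermediate
5 | 2,2,6-trimethyl-4H-1,3-dioxin-4-one | CC1=CC(=O)OC(C)(C)O1 | starting material
6 | acetyl chloride | CC(Cl)=O | starting material
7 | 2,2-dimethyl-6-(2-oxopropyl)-4H-1,3-dioxin-4-one | CC(=O)CC1=CC(=O)OC(C)(C)O1 | intermediate
8 | 1-[(2-pentyl-1,3-dioxolan-2-yl)acetyl]-1H-imidazole | CCCCCC1(CC(=O)n2ccnc2)OCCO1 | intermediate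
9 | 6-[2,4-dioxo-5-(2-pentyl-1,3-dioxolan-2-yl)pentyl]-2,2-dimethyl-4H-1,3-dioxin-4-one | CCCCCC1(CC(=O)CC(=O)CC2=CC(=O)OC(C)(C)O2)OCCO1 | intermediate
10 | benzyl alcohol | OCc1ccccc1 | starting material
11 | 8-(2-pentyl-1,3-dioxolan-2-yl)oct-1-ene-1,3,5,7-tetrone (acylketene) | CCCCCC1(CC(=O)CC(=O)CC(=O)C=C=O)OCCO1 | intermediate
12 | benzyl 3,5,7-trioxo-8-(2-pentyl-1,3-dioxolan-2-yl)octanoate | CCCCCC1(CC(=O)CC(=O)CC(=O)CC(=O)OCc2ccccc2)OCCO1 | intermediate
13 | benzyl 2-hydroxy-4,6-dioxo-2-[(2-pentyl-1,3-dioxolan-2-yl)methyl]cyclohexane-1-carboxylate | CCCCCC1(CC2(O)CC(=O)CC(=O)C2C(=O)OCc2ccccc2)OCCO1 | intermediate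
14 | benzyl 2,4-dihydroxy-6-[(2-pentyl-1,3-dioxolan-2-yl)methyl]benzoate | CCCCCC1(Cc2cc(O)cc(O)c2C(=O)OCc2ccccc2)OCCO1 | intermediate
15 | benzyl 4-(allyloxy)-2-hydroxy-6-[(2-pentyl-1,3-dioxolan-2-yl)methyl]benzoate | CCCCCC1(Cc2cc(OCC=C)cc(O)c2C(=O)OCc2ccccc2)OCCO1 | intermediate
16 | benzyl 4-(allyloxy)-2-methoxy-6-[(2-pentyl-1,3-dioxolan-2-yl)methyl]benzoate | CCCCCC1(Cc2cc(OCC=C)cc(OC)c2C(=O)OCc2ccccc2)OCCO1 | intermediate
17 | benzyl 4-hydroxy-2-methoxy-6-[(2-pentyl-1,3-dioxolan-2-yl)methyl]benzoate | CCCCCC1(Cc2cc(O)cc(OC)c2C(=O)OCc2ccccc2)OCCO1 | intermediate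
18 | benzyl 2-hydroxy-4-methoxy-6-[(2-pentyl-1,3-dioxolan-2-yl)methyl]benzoate | CCCCCC1(Cc2cc(OC)cc(O)c2C(=O)OCc2ccccc2)OCCO1 | intermediate
19 | benzyl 4-methoxy-2-(methoxymethoxy)-6-[(2-pentyl-1,3-dioxolan-2-yl)methyl]benzoate | CCCCCC1(Cc2cc(OC)cc(OCOC)c2C(=O)OCc2ccccc2)OCCO1 | intermediate
20 | 4-methoxy-2-(methoxymethoxy)-6-[(2-pentyl-1,3-dioxolan-2-yl)methyl]benzoic acid | CCCCCC1(Cc2cc(OC)cc(OCOC)c2C(=O)O)OCCO1 | intermediate
21 | benzyl 4-{[4-methoxy-2-(methoxymethoxy)-6-[(2-pentyl-1,3-dioxolan-2-yl)methyl]benzoyl]oxy}-2-methoxy-6-[(2-pentyl-1,3-dioxolan-2-yl)methyl]benzoate | CCCCCC1(Cc2cc(OC)cc(OCOC)c2C(=O)Oc2cc(CC3(CCCCC)OCCO3)c(C(=O)OCc3ccccc3)c(OC)c2)OCCO1 | intermediate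
22 | benzyl 4-{[2-hydroxy-4-methoxy-6-(2-oxoheptyl)benzoyl]oxy}-2-methoxy-6-(2-oxoheptyl)benzoate | CCCCCC(=O)Cc1cc(OC)cc(O)c1C(=O)Oc1cc(CC(=O)CCCCC)c(C(=O)OCc2ccccc2)c(OC)c1 | intermediate
23 | 4-{[2-hydroxy-4-methoxy-6-(2-oxoheptyl)benzoyl]oxy}-2-methoxy-6-(2-oxoheptyl)benzoic acid | CCCCCC(=O)Cc1cc(OC)cc(O)c1C(=O)Oc1cc(CC(=O)CCCCC)c(C(=O)O)c(OC)c1 | target

**Step count**

Total steps: 14. Longest linear sequence: 10 steps (steps 1, 2, 4, 5, 6, 7, 8, 12, 13, 14 from compound 1; the ring A branch through steps 9 to 11 is equally long).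

**Steps most likely to fail**

Step 4. Proton transfer from the α-methylene of the acyl imidazolide, or from the product, to the strongly basic dianion can outrun C-acylation, and the enolate so formed can expel a ketal oxygen; O-acylation and double acylation would drain material further. The fallback sets out from 5 and 4 and returns at 9. The lithium dienolate of 5 (LiN(SiMe3)2, THF, −78 °C) is acylated with allyl 3-chloro-3-oxopropanoate to give allyl 4-(2,2-dimethyl-4-oxo-4H-1,3-dioxin-6-yl)-3-oxobutanoate F1. Acid 4 is converted under neutral conditions with 1-chloro-N,N,2-trimethylprop-1-en-1-amine into (2-pentyl-1,3-dioxolan-2-yl)acetyl chloride F2. F1 is then C-acylated by F2 at its doubly activated methylene (MgCl2, pyridine, CH2Cl2) to allyl 2-[(2,2-dimethyl-4-oxo-4H-1,3-dioxin-6-yl)acetyl]-3-oxo-4-(2-pentyl-1,3-dioxolan-2-yl)butanoate F3. Pd(PPh3)4 with morpholine removes the allyl group, and the β-keto acid loses CO2 to give 9. No dianion is involved, so the ketal never meets a strong base.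

Step 5. The acylketene or the triketo ester may be intercepted by an internal enol oxygen and lactonise to a pyranone, the aldol adduct may dehydrate sluggishly under the weak acid that the dioxolane tolerates, and stronger acid would strip the ketal. Because this single step supplies both rings, any such loss is felt twice. The fallback sets out from 9 and returns at 14. Et3N in CH2Cl2 at room temperature should cyclise 9 with the dioxinone intact, through the same chain C2-to-C7 aldol closure, to 7-hydroxy-2,2-dimethyl-5-[(2-pentyl-1,3-dioxolan-2-yl)methyl]-4H-1,3-benzodioxin-4-one F4. Because no ketene is generated, no pyranone channel is open. Excess NaH and benzyl alcohol in THF, with warming if needed, then open the acetonide by transesterification to 14.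

Step 12. Acyl transfer from the O-acylisourea of a doubly ortho-substituted acid to a weakly nucleophilic phenol may be slow, so that rearrangement to the N-acylurea takes over, and the free acid may meanwhile attack its neighbouring methoxymethyl ether or ketal. The fallback sets out from 20 and returns at 21. Cyanuric fluoride and pyridine in CH2Cl2 convert 20 into 4-methoxy-2-(methoxymethoxy)-6-[(2-pentyl-1,3-dioxolan-2-yl)methyl]benzoyl fluoride F5, a small acyl donor that tolerates hindrance and is formed in a buffered medium. F5 then acylates the phenoxide made from 17 and Cs2CO3 in MeCN to give 21.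

**Further compounds**

F1 | step 4 | allyl 4-(2,2-dimethyl-4-oxo-4H-1,3-dioxin-6-yl)-3-oxobutanoate | C=CCOC(=O)CC(=O)CC1=CC(=O)OC(C)(C)O1
F2 | step 4 | (2-pentyl-1,3-dioxolan-2-yl)acetyl chloride | CCCCCC1(CC(Cl)=O)OCCO1
F3 | step 4 | allyl 2-[(2,2-dimethyl-4-oxo-4H-1,3-dioxin-6-yl)acetyl]-3-oxo-4-(2-pentyl-1,3-dioxolan-2-yl)butanoate | C=CCOC(=O)C(C(=O)CC1=CC(=O)OC(C)(C)O1)C(=O)CC1(CCCCC)OCCO1
F4 | step 5 | 7-hydroxy-2,2-dimethyl-5-[(2-pentyl-1,3-dioxolan-2-yl)methyl]-4H-1,3-benzodioxin-4-one | CCCCCC1(Cc2cc(O)cc3OC(C)(C)OC(=O)c23)OCCO1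
F5 | step 12 | 4-methoxy-2-(methoxymethoxy)-6-[(2-pentyl-1,3-dioxolan-2-yl)methyl]benzoyl fluoride | CCCCCC1(Cc2cc(OC)cc(OCOC)c2C(=O)F)OCCO1
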